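**Stereochemistry note:** Glyinflanin D has no stereocenters, so the single-enantiomer requirement is trivially met and nothing needs to be set or protected against scrambling.
**Assumption:** The prenal/pyridine chromenylation of 2,4-dihydroxyacetophenone is taken to favour the linear 6-acetyl-7-hydroxy isomer over the angular 8-acetyl isomer. I assume the angular minor product is removable by chromatography.

## Retrosynthesis
- Target **1** is a 1,3-diaryl-propane-1,3-dione (a dibenzoylmethane). Disconnect it at the C(O)–CH2 bond by a crossed Claisen condensation.
- This gives o-hydroxyacetophenone chromene **2** (the enolate donor) and methyl chromene-6-carboxylate **3** (the acylating ester).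
- Each 2,2-dimethyl-2H-chromene is built in one step from a phenol and prenal (**6**), by ortho-condensation followed by oxa-6π electrocyclization.
- The phenol precursors are 2,4-dihydroxyacetophenone (**4**) for **2** and methyl 4-hydroxybenzoate (**5**) for **3**.
- Order of ring formation: both pyran rings first, in parallel, then the diketone C–C bond last. No protecting groups are needed.

## Forward route

**Step 1**
Reactants: **5** methyl 4-hydroxybenzoate; **6** 3-methylbut-2-enal (prenal)
Product: **3** methyl 2,2-dimethyl-2H-chromene-6-carboxylate
Conditions: **6** (3 equiv), pyridine, 130 °C, sealed tube, 24 h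
Reagents that add atoms: none (prenal is a reactant, and water is lost)
Why: Pyridine-mediated ortho-hydroxyalkenylation of the phenol gives an o-quinone methide/dienone, which undergoes 6π-oxa-electrocyclization to the chromene. Both ortho positions of the para-substituted phenol are equivalent, so there is no regiochemistry issue, and no stereocenter is formed (C2 carries two methyls).

**Step 2**
Reactants: **4** 2,4-dihydroxyacetophenone; **6** prenal
Product: **2** 6-acetyl-7-hydroxy-2,2-dimethyl-2H-chromene
Conditions: **6** (2 equiv), pyridine, 115 °C (reflux), 16 h; chromatography to remove the angular isomer
Reagents that add atoms: none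
Why: The 2-OH is hydrogen-bonded to the acetyl group and unreactive, so the 4-OH directs condensation at the less hindered C5. Oxa-6π-electrocyclization then gives the linear chromene with the acetyl group ortho to the free phenol, as in the target's right-hand ring. The product is achiral.

**Step 3**
Reactants: **2** 6-acetyl-7-hydroxy-2,2-dimethylchromene; **3** methyl 2,2-dimethylchromene-6-carboxylate
Product: **1** Glyinflanin D
Conditions: NaH (4 equiv), THF, 0 °C → 65 °C, 12 h; quench with aq NH4Cl, then adjust to pH ~5 with dilute HCl
Reagents that add atoms: none (methanol is lost)
Why: Excess NaH forms the phenoxide and then the methyl ketone enolate. This dianion attacks the methyl ester (crossed Claisen condensation), and the resulting chelated 1,3-diketonate is deprotonated, which drives the reaction. Ester **3** has no α-hydrogens and cannot self-condense. The trisubstituted-free chromene alkenes and the aryl ethers survive basic conditions, and the mild acidic work-up protects the chromenes. The product is achiral.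

## Checks
- **Target match:** Product **1** contains two 2,2-dimethyl-2H-chromene units joined through ArC(=O)CH2C(=O)Ar. The hydroxylated ring has the OH ortho to the carbonyl and the pyran O para to it, matching the SMILES.
- **Atom balance:**
  - Step 1: C8H8O3 + C5H8O − H2O = C13H14O3 (**3**).
  - Step 2: C8H8O3 + C5H8O − H2O = C13H14O3 (**2**).
  - Step 3: C13H14O3 + C13H14O3 − CH4O = C25H24O5, the formula of **1**.
- **Functional-group survival:** Pyridine and heat leave the ester and ketone intact. NaH does not touch the chromene C=C bonds.
- **Stereocenters:** None exist, so none can be scrambled.

## Compound list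
1 | Glyinflanin D | CC1(C)C=Cc2cc(C(=O)CC(=O)c3cc4c(cc3O)OC(C)(C)C=C4)ccc2O1 | target
2 | 6-acetyl-7-hydroxy-2,2-dimethyl-2H-chromene | CC(=O)c1cc2C=CC(C)(C)Oc2cc1O | intermediate
3 | methyl 2,2-dimethyl-2H-chromene-6-carboxylate | COC(=O)c1ccc2OC(C)(C)C=Cc2c1 | intermediate
4 | 2,4-dihydroxyacetophenone | CC(=O)c1ccc(O)cc1O | starting material
5 | methyl 4-hydroxybenzoate | COC(=O)c1ccc(O)cc1 | starting material
6 | 3-methylbut-2-enal (prenal) | CC(C)=CC=O | starting material

## Totals
Total steps: 3. Longest linear sequence: 2 steps (Step 1 or 2, then Step 3).

## Three steps most likely to fail
1. **Step 3 (direct Claisen of a phenoxide-bearing ketone with a deactivated aryl ester).** It may give low conversion or self-condensation of **2**.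
   Fallback: use a Baker–Venkataraman route. Hydrolyse **3** to the acid (LiOH), couple it with phenol **2** (EDC, DMAP) to give the aryl ester, then rearrange with KOtBu in THF or DMSO.
2. **Step 2 (linear versus angular regioselectivity, moderate yield).**
   Fallback: selectively 4-O-propargylate **4** with 3-chloro-3-methylbut-1-yne (K2CO3, KI, acetone). Then cyclize the aryl propargyl ether thermally (PhNEt2, 200 °C) or with a gold/silver catalyst, again separating the isomers.
3. **Step 1 (electron-poor phenol, sluggish chromene formation).**
   Fallback: O-propargylate **5** with 3-chloro-3-methylbut-1-yne and CuCl/DBU or K2CO3/KI, then cyclize by Claisen rearrangement and 6π-electrocyclization in refluxing PhNEt2.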